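**Strategy**

The route rests on cutting the O1–C2 bond of ring C. C2 is a benzylic carbon flanked by the ring A oxygen O1 and by C3, so it is the branched end of a 4-methoxycinnamyl unit. An iridium-catalysed allylic etherification joins the phenoxide of a fully substituted 2-hydroxyacetophenone (ring A, already carrying C4 as its acetyl carbon) to the cinnamyl methyl carbonate. This makes O1–C2 and the C2 stereocentre in one operation and leaves a vinyl group as latent C3. Ring C is then closed at C3–C4 by silyl enol ether–olefin metathesis, far from the stereocentre, and unmasking the ketone gives the flavanone.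

Key step: step 5

Remark: L is (Sa,Sc,Sc)-O,O'-(1,1'-binaphthalene-2,2'-diyl) N,N-bis(1-phenylethyl)phosphoramidite; it is assumed, from the usual sense of induction of this catalyst class with heteroatom nucleophiles, to give the S ether, which is to be checked on the first run, the (Ra,Rc,Rc) ligand being used instead if the R ether forms.

**Route**

Step 1
Reactants: 1 1,2,3,4-tetramethoxybenzene
Product: 3 2,3,4,5-tetramethoxybenzaldehyde, via aryl iminium salt 2 (not isolated)
Conditions: POCl3, DMF, 0 → 75 °C; then ice–water
Reagents that add atoms: N,N-dimethylformamide, CN(C)C=O; water, O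
Why: Vilsmeier–Haack formylation, in which the chloroiminium ion attacks one of the two equivalent free ring positions (each ortho and para to methoxy groups) and the iminium salt is hydrolysed to the aldehyde on aqueous work-up.

Step 2
Reactants: 3 2,3,4,5-tetramethoxybenzaldehyde
Product: 5 2,3,4,5-tetramethoxyphenol, via aryl formate 4 (not isolated)
Conditions: mCPBA, CH2Cl2, 0 °C → rt; aq. NaHCO3 wash; then K2CO3 (10 mol%), MeOH, rt, under N2
Reagents that add atoms: 3-chloroperoxybenzoic acid, OOC(=O)c1cccc(Cl)c1
Why: Dakin-type Baeyer–Villiger oxidation, in which the electron-rich aryl group migrates to oxygen in the peracid adduct and the resulting formate is methanolysed to the phenol.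

Step 3
Reactants: 5 2,3,4,5-tetramethoxyphenol
Product: 7 1-(2-hydroxy-3,4,5,6-tetramethoxyphenyl)ethan-1-one, via difluoroboron chelate 6 (not isolated)
Conditions: AcOH, BF3·OEt2, 80 °C; then H2O, EtOH, 60 °C
Reagents that add atoms: acetic acid, CC(=O)O
Why: Boron trifluoride-mediated Friedel–Crafts C-acetylation (equivalently O-acetylation and Fries shift) at the single free ring position, which lies ortho to the hydroxyl, the ketone being held as its BF2 chelate until water releases it.

Step 4
Reactants: 8 (E)-3-(4-methoxyphenyl)prop-2-en-1-ol; 9 methyl chloroformate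
Product: 10 (E)-3-(4-methoxyphenyl)prop-2-en-1-yl methyl carbonate
Conditions: pyridine, CH2Cl2, 0 °C
Reagents that add atoms: methyl chloroformate (9), COC(Cl)=O
Why: O-acylation of a primary allylic alcohol by a chloroformate, with pyridine taking up HCl so that the acid-labile anisyl allyl system never meets acid.

Step 5
Reactants: 7 1-(2-hydroxy-3,4,5,6-tetramethoxyphenyl)ethan-1-one; 10 (E)-3-(4-methoxyphenyl)prop-2-en-1-yl methyl carbonate
Product: 12 (S)-1-[2,3,4,5-tetramethoxy-6-{[1-(4-methoxyphenyl)prop-2-en-1-yl]oxy}phenyl]ethan-1-one, via lithium aryloxide 11 (not isolated)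
Conditions: 7 (1.2 equiv), LiN(SiMe3)2 (1.1 equiv), THF, 0 °C; then 10 (1.0 equiv), [Ir(cod)Cl]2 (2 mol%), (Sa,Sc,Sc)-L (4 mol%, pre-activated with n-PrNH2), THF, 0 °C → rt
Reagents that add atoms: none
Why: The cyclometalated complex of monovalent iridium formed from [Ir(cod)Cl]2 and L ionises carbonate 10, with loss of CO2 and methoxide, to an allyl complex of trivalent iridium, and aryloxide 11 attacks its aryl-bearing terminus from the face opposite the metal to forge O1–C2 while the vinyl group that will become C3 is left behind. The closest known reaction is the iridium–phosphoramidite allylic etherification of alkali metal aryloxides with cinnamyl carbonates, which delivers branched aryl allyl ethers. No ring is closed here. The C2 stereocentre is controlled by the catalyst alone, since the chiral iridacycle binds one enantioface of the allyl unit and so exposes a single face of the benzylic terminus, the (Sa,Sc,Sc) ligand being chosen for the S ether. The step needs branched over linear regioselectivity, which the aryl substituent on the allyl unit and this catalyst class favour, and chemoselectivity for oxygen, which is secured because every carbon of ring A is substituted and the weakly basic aryloxide does not enolise the acetyl group. Carbonate 10 is the limiting partner and the mixture is kept at or below room temperature and quenched at full conversion, because the anisyl-stabilised branched ether can re-ionise on the catalyst and lose regio- and enantiopurity.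

Step 6
Reactants: 12 (S)-1-[2,3,4,5-tetramethoxy-6-{[1-(4-methoxyphenyl)prop-2-en-1-yl]oxy}phenyl]ethan-1-one
Product: 14 (S)-tert-butyl(dimethyl){[1-(2,3,4,5-tetramethoxy-6-{[1-(4-methoxyphenyl)prop-2-en-1-yl]oxy}phenyl)ethenyl]oxy}silane, via potassium enolate 13 (not isolated)
Conditions: KN(SiMe3)2, THF, −78 °C; then tBuMe2SiCl, −78 → 0 °C
Reagents that add atoms: tert-butyldimethylsilyl chloride, CC(C)(C)[Si](C)(C)Cl
Why: Kinetic deprotonation of the methyl ketone and O-silylation of the potassium enolate (silyl enol ether formation), with no Lewis acid present that could ionise the benzylic, allylic C2–O1 bond and a base too weak to remove the C2 hydrogen at −78 °C, so the stereocentre is untouched.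

Step 7
Reactants: 14 (S)-tert-butyl(dimethyl){[1-(2,3,4,5-tetramethoxy-6-{[1-(4-methoxyphenyl)prop-2-en-1-yl]oxy}phenyl)ethenyl]oxy}silane
Product: 16 (2S)-5,6,7,8-tetramethoxy-2-(4-methoxyphenyl)chroman-4-one [(2S)-5,6,7,8,4'-pentamethoxyflavanone], via silyloxychromene 15 (not isolated)
Conditions: second-generation Grubbs catalyst RuCl2(H2IMes)(PCy3)(=CHPh) (5 mol%), 1,4-benzoquinone (10 mol%), CH2Cl2 (0.01 M), 40 °C, dark; then Bu4NF, AcOH, THF, 0 °C
Reagents that add atoms: none
Why: Ring-closing silyl enol ether–olefin metathesis (the ruthenium carbene loads on the monosubstituted vinyl group, closes the six-membered ring C onto the 1,1-disubstituted enol ether to form C3=C4 and releases ethene) followed by buffered fluoride desilylation, in which C3 is protonated under near-neutral conditions, so that neither operation touches C2 and no strong acid or base is present that could open ring C to the chalcone.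

**Compound list**

1 | 1,2,3,4-tetramethoxybenzene | COc1ccc(OC)c(OC)c1OC | starting material
2 | N,N-dimethyl-1-(2,3,4,5-tetramethoxyphenyl)methaniminium dichlorophosphate | C[N+](C)=Cc1cc(OC)c(OC)c(OC)c1OC.[O-]P(=O)(Cl)Cl | intermediate
3 | 2,3,4,5-tetramethoxybenzaldehyde | COc1cc(C=O)c(OC)c(OC)c1OC | intermediate
4 | 2,3,4,5-tetramethoxyphenyl formate | COc1cc(OC=O)c(OC)c(OC)c1OC | intermediate
5 | 2,3,4,5-tetramethoxyphenol | COc1cc(O)c(OC)c(OC)c1OC | intermediate
6 | 2,2-difluoro-5,6,7,8-tetramethoxy-4-methyl-1,3,2-benzodioxaborinine (difluoroboron chelate of 7) | CC1=[O+][B-](F)(F)Oc2c(OC)c(OC)c(OC)c(OC)c12 | intermediate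
7 | 1-(2-hydroxy-3,4,5,6-tetramethoxyphenyl)ethan-1-one | CC(=O)c1c(O)c(OC)c(OC)c(OC)c1OC | intermediate
8 | (E)-3-(4-methoxyphenyl)prop-2-en-1-ol | COc1ccc(/C=C/CO)cc1 | starting material
9 | methyl chloroformate | COC(Cl)=O | starting material
10 | (E)-3-(4-methoxyphenyl)prop-2-en-1-yl methyl carbonate | COC(=O)OC/C=C/c1ccc(OC)cc1 | intermediate
11 | lithium 2-acetyl-3,4,5,6-tetramethoxyphenolate | CC(=O)c1c([O-])c(OC)c(OC)c(OC)c1OC.[Li+] | intermediate
12 | (S)-1-[2,3,4,5-tetramethoxy-6-{[1-(4-methoxyphenyl)prop-2-en-1-yl]oxy}phenyl]ethan-1-one | COc1ccc([C@H](C=C)Oc2c(OC)c(OC)c(OC)c(OC)c2C(C)=O)cc1 | intermediate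
13 | potassium (S)-1-(2,3,4,5-tetramethoxy-6-{[1-(4-methoxyphenyl)prop-2-en-1-yl]oxy}phenyl)ethen-1-olate | COc1ccc([C@H](C=C)Oc2c(OC)c(OC)c(OC)c(OC)c2C(=C)[O-])cc1.[K+] | intermediate
14 | (S)-tert-butyl(dimethyl){[1-(2,3,4,5-tetramethoxy-6-{[1-(4-methoxyphenyl)prop-2-en-1-yl]oxy}phenyl)ethenyl]oxy}silane | COc1ccc([C@H](C=C)Oc2c(OC)c(OC)c(OC)c(OC)c2C(=C)O[Si](C)(C)C(C)(C)C)cc1 | intermediate
15 | (2S)-4-[(tert-butyldimethylsilyl)oxy]-5,6,7,8-tetramethoxy-2-(4-methoxyphenyl)-2H-chromene | COc1ccc([C@@H]2C=C(O[Si](C)(C)C(C)(C)C)c3c(OC)c(OC)c(OC)c(OC)c3O2)cc1 | intermediate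
16 | (2S)-5,6,7,8-tetramethoxy-2-(4-methoxyphenyl)chroman-4-one, (2S)-5,6,7,8,4'-pentamethoxyflavanone | COc1ccc([C@@H]2CC(=O)c3c(OC)c(OC)c(OC)c(OC)c3O2)cc1 | target

**Step count and risks**

Total step count: 7. Longest linear sequence: 6 (steps 1, 2, 3, 5, 6, 7, from compound 1).

The three steps most likely to fail:

1. Step 5. The hindered, chelated aryloxide may attack the allyl complex slowly, so that the carbonate decomposes first. The branched ether may also re-ionise on the catalyst, which would erode branched selectivity and enantiopurity. The fallback sets out from 7 and comes back to the route at 16, and it sets C2 by C–C instead of C–O bond formation. Heating 7 with N,N-dimethylformamide dimethyl acetal should give the enaminone (E)-3-(dimethylamino)-1-(2-hydroxy-3,4,5,6-tetramethoxyphenyl)prop-2-en-1-one F1. Treatment with HCl in CH2Cl2 should cyclise it, with loss of dimethylamine, to 5,6,7,8-tetramethoxy-4H-chromen-4-one F2. Conjugate addition of 4-methoxyphenylboronic acid to F2, catalysed by Pd(OCOCF3)2 (divalent palladium) and an enantiopure 4-tert-butyl-2-(pyridin-2-yl)-4,5-dihydrooxazole ligand (NH4PF6, water, 1,2-dichloroethane, 60 °C), is a known way to flavanones and should give 16 directly. The ligand enantiomer would be chosen for the 2S product.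

2. Step 7. The ruthenium carbene may fail to engage the 1,1-disubstituted enol ether, which sits between two ortho substituents. Ruthenium hydrides may shift the allyl ether double bond. Thermal electrocyclic opening of the chromene may scramble C2. The fallback sets out from 7 and comes back at 16. Claisen–Schmidt condensation of 7 with 4-methoxybenzaldehyde (KOH, EtOH) should give the chalcone (E)-1-(2-hydroxy-3,4,5,6-tetramethoxyphenyl)-3-(4-methoxyphenyl)prop-2-en-1-one F3. NaOAc in refluxing ethanol should close ring C by intramolecular oxa-Michael addition to the racemic flavanone rac-5,6,7,8-tetramethoxy-2-(4-methoxyphenyl)chroman-4-one F4. Preparative chromatography on a chiral stationary phase would then deliver 16. The unwanted (2R)-5,6,7,8-tetramethoxy-2-(4-methoxyphenyl)chroman-4-one F5 would be returned to F4 by brief base treatment, which equilibrates C2 through the chalcone.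

3. Step 3. Hot BF3 may cleave methyl ethers next to the chelating carbonyl, and C-acylation of the crowded ring may stay incomplete. The fallback sets out from 5 and comes back at 7, replacing electrophilic acylation by directed metalation. MOMCl and iPr2NEt in CH2Cl2 should give 1,2,3,4-tetramethoxy-5-(methoxymethoxy)benzene F6. n-BuLi and TMEDA in THF (−78 → 0 °C) should remove the only ring hydrogen, which is flanked by two oxygen substituents, to give [2,3,4,5-tetramethoxy-6-(methoxymethoxy)phenyl]lithium F7. Quenching with N-methoxy-N-methylacetamide should give 1-[2,3,4,5-tetramethoxy-6-(methoxymethoxy)phenyl]ethan-1-one F8. HCl in MeOH would cleave the acetal to 7.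

**Further compounds**

F1 | step 5 | (E)-3-(dimethylamino)-1-(2-hydroxy-3,4,5,6-tetramethoxyphenyl)prop-2-en-1-one | CN(C)/C=C/C(=O)c1c(O)c(OC)c(OC)c(OC)c1OC
F2 | step 5 | 5,6,7,8-tetramethoxy-4H-chromen-4-one | O=c1ccoc2c(OC)c(OC)c(OC)c(OC)c12
F3 | step 7 | (E)-1-(2-hydroxy-3,4,5,6-tetramethoxyphenyl)-3-(4-methoxyphenyl)prop-2-en-1-one | COc1ccc(/C=C/C(=O)c2c(O)c(OC)c(OC)c(OC)c2OC)cc1
F4 | step 7 | rac-5,6,7,8-tetramethoxy-2-(4-methoxyphenyl)chroman-4-one | COc1ccc(C2CC(=O)c3c(OC)c(OC)c(OC)c(OC)c3O2)cc1
F5 | step 7 | (2R)-5,6,7,8-tetramethoxy-2-(4-methoxyphenyl)chroman-4-one | COc1ccc([C@H]2CC(=O)c3c(OC)c(OC)c(OC)c(OC)c3O2)cc1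
F6 | step 3 | 1,2,3,4-tetramethoxy-5-(methoxymethoxy)benzene | COCOc1cc(OC)c(OC)c(OC)c1OC
F7 | step 3 | [2,3,4,5-tetramethoxy-6-(methoxymethoxy)phenyl]lithium | [Li]c1c(OC)c(OC)c(OC)c(OC)c1OCOC
F8 | step 3 | 1-[2,3,4,5-tetramethoxy-6-(methoxymethoxy)phenyl]ethan-1-one | CC(=O)c1c(OC)c(OC)c(OC)c(OC)c1OCOC
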